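**Plan**

1. Numbering: the central benzene is ring A; its position 1 bears the methide carbon, position 2 the resorcinol ring B, positions 3 and 4 hydrogen, position 5 the hydroxymethyl group and position 6 the arylethynyl group. Ring B is counted from its carbon bonded to ring A, so its hydroxyls sit on position 2 (ortho) and position 4 (para).
2. Enabling feature: the two C–H positions 3 and 4 of ring A lie next to the ortho hydroxyl of ring B and to the hydroxymethyl oxygen on position 5. A silicon on position 3 can therefore be tied to the ring B ortho oxygen in a six-membered ring and a silicon on position 4 to the hydroxymethyl oxygen in a five-membered ring, and both can later be exchanged for hydrogen.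
3. Retrosynthesis: the methide carbon is cut from one para-oxyphenyl group (aryllithium plus diaryl ketone; acid then gives the quinone methide). The two ring A C–H bonds and the two O–H bonds go back to two Si(iPr)2 tethers. Ring A is cut between positions 2 and 3, 4 and 5, and 6 and 1 into the three triple bonds of one triyne (ynone, bis-silylethyne, inner bond of a 1,3-diyne).
4. The triyne is cut at its two Si–O bonds, at one Si–C(sp) bond, at the ring B–C(sp) bond (Sonogashira) and at the diyne C(sp)–C(sp) bond (Cadiot–Chodkiewicz).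
5. Forward: diynol, first silicon, second silicon with the iodophenol, ynone arm. One cyclotrimerisation then closes ring A together with the oxasilole and oxasiline rings, fluoride removes both silicon atoms, and the last aryl group plus acid complete the quinone methide.
6. Stereochemistry: the target has no stereocentre; the only one on the route (racemic carbinol in 16 and 17) is erased by the oxidation in step 10.

Key step: step 11

Remark: the target is taken as the open para-quinone methide drawn; addition of the ring B ortho hydroxyl to the methide carbon is assumed to be reversible under the final acidic conditions, so that the open conjugated form is the one isolated.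

**Route**

Step 1
Reactants: 1 4-hydroxybenzaldehyde
Product: 2 4-(methoxymethoxy)benzaldehyde
Conditions: MOMCl, iPr2NEt, CH2Cl2, 0 °C → rt
Reagents that add atoms: chloromethyl methyl ether (MOMCl), COCCl
Why: O-alkylation of the phenol with the reactive chloromethyl ether under amine base (Williamson-type acetal formation); the aldehyde is not touched.

Step 2
Reactants: 2 4-(methoxymethoxy)benzaldehyde
Product: 3 1-ethynyl-4-(methoxymethoxy)benzene
Conditions: dimethyl (1-diazo-2-oxopropyl)phosphonate, K2CO3, MeOH, rt
Reagents that add atoms: dimethyl (1-diazo-2-oxopropyl)phosphonate (Ohira–Bestmann reagent), COP(=O)(OC)C(=[N+]=[N-])C(C)=O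
Why: Seyferth–Gilbert homologation in the Ohira–Bestmann version; the diazomethylphosphonate anion formed in situ should convert the non-enolisable aryl aldehyde into the terminal alkyne under mild carbonate conditions that the MOM ether tolerates.

Step 3
Reactants: 3 1-ethynyl-4-(methoxymethoxy)benzene
Product: 4 1-(bromoethynyl)-4-(methoxymethoxy)benzene
Conditions: NBS, AgNO3 (cat.), acetone, rt, dark
Reagents that add atoms: N-bromosuccinimide (NBS), O=C1CCC(=O)N1Br
Why: AgNO3-catalysed bromination of a terminal alkyne through the silver acetylide; under these neutral conditions the mono-oxygenated ring should not be brominated.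

Step 4
Reactants: 4 1-(bromoethynyl)-4-(methoxymethoxy)benzene, 5 propargyl alcohol
Product: 6 5-[4-(methoxymethoxy)phenyl]penta-2,4-diyn-1-ol
Conditions: 5 (excess), CuCl (cat.), NH2OH·HCl, n-BuNH2, H2O/Et2O, 0 °C
Reagents that add atoms: none
Why: Cadiot–Chodkiewicz coupling; the copper acetylide of the cheap alkynol, used in excess, couples with the 1-bromoalkyne while hydroxylamine keeps copper monovalent and so holds back homocoupling.

Step 5
Reactants: 6 5-[4-(methoxymethoxy)phenyl]penta-2,4-diyn-1-ol, 7 ethynylmagnesium bromide, 8 dichlorodiisopropylsilane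
Product: 10 ethynyldiisopropyl({5-[4-(methoxymethoxy)phenyl]penta-2,4-diyn-1-yl}oxy)silane, via chloro(ethynyl)diisopropylsilane 9 (not isolated)
Conditions: 7 into 8, THF, 0 °C → rt; then 6, imidazole, DMF, rt
Reagents that add atoms: none
Why: Substitution at silicon by the alkynyl Grignard reagent should stop after one chloride because of the two isopropyl groups, and imidazole-promoted silylation of the primary alcohol by the remaining Si–Cl bond gives the alkynylsilyl ether (the usual way to silyl ether tethers).

Step 6
Reactants: 11 4-iodoresorcinol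
Product: 12 2-iodo-5-(methoxymethoxy)phenol
Conditions: MOMCl (1.0 equiv), iPr2NEt, CH2Cl2, −20 → 0 °C
Reagents that add atoms: chloromethyl methyl ether (MOMCl), COCCl
Why: Regioselective mono-O-alkylation of a 4-haloresorcinol; the hydroxyl para to iodine is unhindered and the more nucleophilic one, whereas the hydroxyl beside iodine is shielded and less nucleophilic, so one equivalent of MOMCl at low temperature should favour the desired isomer, to be separated from regioisomer and bis-ether by chromatography.

Step 7
Reactants: 10 ethynyldiisopropyl({5-[4-(methoxymethoxy)phenyl]penta-2,4-diyn-1-yl}oxy)silane, 8 dichlorodiisopropylsilane, 12 2-iodo-5-(methoxymethoxy)phenol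
Product: 15 {[2-iodo-5-(methoxymethoxy)phenoxy]diisopropylsilyl}{diisopropyl({5-[4-(methoxymethoxy)phenyl]penta-2,4-diyn-1-yl}oxy)silyl}ethyne, via alkynyllithium 13 (not isolated), via alkynylchlorosilane 14 (not isolated)
Conditions: LiN(SiMe3)2, THF, −78 °C; then 8 (excess), −78 °C → rt; volatiles removed in vacuo; then 12, imidazole, DMF, rt
Reagents that add atoms: none
Why: LiN(SiMe3)2 removes only the silylacetylene proton, the acetylide is silylated once by excess iPr2SiCl2 (nucleophilic substitution at silicon, the second substitution being sterically slow) and the remaining Si–Cl bond is captured by the phenol under imidazole; attaching the aryloxy group last keeps an Si–OAr bond away from the acetylide.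

Step 8
Reactants: 2 4-(methoxymethoxy)benzaldehyde, 7 ethynylmagnesium bromide
Product: 16 rac-1-[4-(methoxymethoxy)phenyl]prop-2-yn-1-ol
Conditions: THF, 0 °C; aq. NH4Cl
Reagents that add atoms: none
Why: 1,2-Addition of the alkynyl Grignard reagent to the aldehyde; the carbinol centre is formed racemic on purpose because step 10 removes it.

Step 9
Reactants: 15 {[2-iodo-5-(methoxymethoxy)phenoxy]diisopropylsilyl}{diisopropyl({5-[4-(methoxymethoxy)phenyl]penta-2,4-diyn-1-yl}oxy)silyl}ethyne, 16 rac-1-[4-(methoxymethoxy)phenyl]prop-2-yn-1-ol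
Product: 17 rac-3-{2-[({[diisopropyl({5-[4-(methoxymethoxy)phenyl]penta-2,4-diyn-1-yl}oxy)silyl]ethynyl}diisopropylsilyl)oxy]-4-(methoxymethoxy)phenyl}-1-[4-(methoxymethoxy)phenyl]prop-2-yn-1-ol
Conditions: PdCl2(PPh3)2 (cat.), CuI (cat.), Et3N/THF, rt, degassed
Reagents that add atoms: none
Why: Sonogashira coupling of the aryl iodide with the terminal alkyne at room temperature; the bis-silylated and diyne triple bonds are internal and inert, and the ring B ortho oxygen is masked as its silyl ether so that no benzofuran can form.

Step 10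
Reactants: 17 rac-3-{2-[({[diisopropyl({5-[4-(methoxymethoxy)phenyl]penta-2,4-diyn-1-yl}oxy)silyl]ethynyl}diisopropylsilyl)oxy]-4-(methoxymethoxy)phenyl}-1-[4-(methoxymethoxy)phenyl]prop-2-yn-1-ol
Product: 18 3-{2-[({[diisopropyl({5-[4-(methoxymethoxy)phenyl]penta-2,4-diyn-1-yl}oxy)silyl]ethynyl}diisopropylsilyl)oxy]-4-(methoxymethoxy)phenyl}-1-[4-(methoxymethoxy)phenyl]prop-2-yn-1-one
Conditions: activated MnO2 (excess), CH2Cl2, rt
Reagents that add atoms: none
Why: MnO2 oxidation of a secondary alcohol that is both benzylic and propargylic gives the ynone under neutral heterogeneous conditions that spare the silyl ethers and MOM groups.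

Step 11
Reactants: 18 3-{2-[({[diisopropyl({5-[4-(methoxymethoxy)phenyl]penta-2,4-diyn-1-yl}oxy)silyl]ethynyl}diisopropylsilyl)oxy]-4-(methoxymethoxy)phenyl}-1-[4-(methoxymethoxy)phenyl]prop-2-yn-1-one
Product: 19 doubly silicon-tethered cyclotrimer: tetracyclic aryl ketone in which hexasubstituted ring A is fused to a 1,1-diisopropyl-1,3-dihydro-2,1-benzoxasilole (silicon on position 4 of ring A; OCH2 on position 5) and to a 6,6-diisopropyl-6H-dibenzo[c,e][1,2]oxasiline (silicon on position 3 of ring A; oxygen on the ortho carbon of ring B; OMOM para on ring B) and carries the 4-(methoxymethoxy)benzoyl group on position 1 and the [4-(methoxymethoxy)phenyl]ethynyl group on position 6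
Conditions: RhCl(PPh3)3 (10 mol%), toluene (0.005 M, degassed), 80 °C
Reagents that add atoms: none
Why: Oxidative cyclisation of the bis-silylated alkyne with the inner triple bond of the diyne on monovalent rhodium should give a trivalent rhodacyclopentadiene (bond between positions 4 and 5 of ring A), the tethered ynone then inserts (bond between positions 2 and 3) and reductive elimination forms the bond between positions 6 and 1 and releases the arene. The closest known reaction type is the fully intramolecular RhCl(PPh3)3- or CpCo(CO)2-mediated [2+2+2] cyclotrimerisation of triynes, including triynes held together by temporary diisopropylsilyl ether tethers. Ring A closes in the [2+2+2] event itself, the five-membered oxasilole closes as a 1,6-diyne-type annulation across the Si–O–CH2 tether and the six-membered oxasiline as a 1,7-diyne-type annulation across the tether that runs from silicon through the ring B ortho oxygen and two ring B carbons. No stereocentre is formed. The step needs reaction at the inner and not the outer triple bond of the diyne and a single orientation of the ynone; both follow from the tethers, because the outer triple bond could only react through a seven-membered ring that would contain a triple bond, and the ynone is anchored through ring B so that its alkyne carbon bonded to ring B must join the silicon-bearing position 3 of ring A. High dilution is used to keep intermolecular oligomerisation behind the intramolecular pathway.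

Step 12
Reactants: 19 doubly silicon-tethered cyclotrimer (tetracyclic aryl ketone)
Product: 21 {2'-hydroxy-4-(hydroxymethyl)-4'-(methoxymethoxy)-3-{[4-(methoxymethoxy)phenyl]ethynyl}-[1,1'-biphenyl]-2-yl}[4-(methoxymethoxy)phenyl]methanone, via bis(fluorosilyl) diol 20 (not isolated)
Conditions: Bu4NF (excess), THF/DMF, H2O (few equiv), 60 °C
Reagents that add atoms: none
Why: Fluoride first opens both Si–O bonds and then, through pentacoordinate fluorosiliconates, cleaves the two aryl–Si bonds by ipso-protonation (fluoride-mediated protodesilylation of aryl(alkoxy)diisopropylsilanes, the standard removal of such tethers); the electron-poor ring A helps, its position 4 being para to the ketone, and water supplies the protons and keeps the freed benzylic alkoxide protonated.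

Step 13
Reactants: 22 4-bromophenol
Product: 23 1-bromo-4-(methoxymethoxy)benzene
Conditions: MOMCl, iPr2NEt, CH2Cl2, 0 °C → rt
Reagents that add atoms: chloromethyl methyl ether (MOMCl), COCCl
Why: Phenol O-alkylation with MOMCl under amine base, as in step 1.

Step 14
Reactants: 21 {2'-hydroxy-4-(hydroxymethyl)-4'-(methoxymethoxy)-3-{[4-(methoxymethoxy)phenyl]ethynyl}-[1,1'-biphenyl]-2-yl}[4-(methoxymethoxy)phenyl]methanone, 23 1-bromo-4-(methoxymethoxy)benzene
Product: 25 {2'-hydroxy-4-(hydroxymethyl)-4'-(methoxymethoxy)-3-{[4-(methoxymethoxy)phenyl]ethynyl}-[1,1'-biphenyl]-2-yl}bis[4-(methoxymethoxy)phenyl]methanol, via 4-(methoxymethoxy)phenyllithium 24 (not isolated)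
Conditions: 23, n-BuLi, THF, −78 °C; then 21 (aryllithium in excess), −78 → 0 °C; aq. NH4Cl
Reagents that add atoms: none
Why: Bromine–lithium exchange gives the aryllithium, which first deprotonates the two hydroxyls (any lactol between the ring B ortho hydroxyl and the ketone reopens as the phenoxide) and then undergoes 1,2-addition to the non-enolisable diaryl ketone; the carbinol carbon then carries two identical aryl groups, so no stereocentre arises.

Step 15
Reactants: 25 {2'-hydroxy-4-(hydroxymethyl)-4'-(methoxymethoxy)-3-{[4-(methoxymethoxy)phenyl]ethynyl}-[1,1'-biphenyl]-2-yl}bis[4-(methoxymethoxy)phenyl]methanol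
Product: 27 selaginellin F, via deprotected triarylcarbinol 26 (not isolated)
Conditions: aq. HCl, MeOH/THF, rt → 40 °C; NaHCO3 work-up
Reagents that add atoms: none
Why: Acid-catalysed acetal exchange with methanol removes the four MOM groups (formaldehyde is carried off as dimethoxymethane, away from the electron-rich ring B), and the carbinol flanked by two para-hydroxyphenyl groups ionises and loses water to give the para-quinone methide (acid-induced dehydration of a para-hydroxytriarylcarbinol); the primary benzylic alcohol on ring A should not ionise under these conditions.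

**Compound list**

1 | 4-hydroxybenzaldehyde | O=Cc1ccc(O)cc1 | starting material
2 | 4-(methoxymethoxy)benzaldehyde | COCOc1ccc(C=O)cc1 | intermediate
3 | 1-ethynyl-4-(methoxymethoxy)benzene | C#Cc1ccc(OCOC)cc1 | intermediate
4 | 1-(bromoethynyl)-4-(methoxymethoxy)benzene | BrC#Cc1ccc(OCOC)cc1 | intermediate
5 | propargyl alcohol (prop-2-yn-1-ol) | C#CCO | starting material
6 | 5-[4-(methoxymethoxy)phenyl]penta-2,4-diyn-1-ol | OCC#CC#Cc1ccc(OCOC)cc1 | intermediate
7 | ethynylmagnesium bromide (THF solution) | C#C[Mg]Br | starting material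
8 | dichlorodiisopropylsilane | CC(C)[Si](Cl)(Cl)C(C)C | starting material
9 | chloro(ethynyl)diisopropylsilane | C#C[Si](Cl)(C(C)C)C(C)C | intermediate
10 | ethynyldiisopropyl({5-[4-(methoxymethoxy)phenyl]penta-2,4-diyn-1-yl}oxy)silane | C#C[Si](C(C)C)(C(C)C)OCC#CC#Cc1ccc(OCOC)cc1 | intermediate
11 | 4-iodoresorcinol (4-iodobenzene-1,3-diol) | Oc1ccc(I)c(O)c1 | starting material
12 | 2-iodo-5-(methoxymethoxy)phenol | Oc1cc(OCOC)ccc1I | intermediate
13 | {[diisopropyl({5-[4-(methoxymethoxy)phenyl]penta-2,4-diyn-1-yl}oxy)silyl]ethynyl}lithium | [Li]C#C[Si](C(C)C)(C(C)C)OCC#CC#Cc1ccc(OCOC)cc1 | intermediate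
14 | chloro{[diisopropyl({5-[4-(methoxymethoxy)phenyl]penta-2,4-diyn-1-yl}oxy)silyl]ethynyl}diisopropylsilane | CC(C)[Si](Cl)(C(C)C)C#C[Si](C(C)C)(C(C)C)OCC#CC#Cc1ccc(OCOC)cc1 | intermediate
15 | {[2-iodo-5-(methoxymethoxy)phenoxy]diisopropylsilyl}{diisopropyl({5-[4-(methoxymethoxy)phenyl]penta-2,4-diyn-1-yl}oxy)silyl}ethyne | CC(C)[Si](C(C)C)(OCC#CC#Cc1ccc(OCOC)cc1)C#C[Si](C(C)C)(C(C)C)Oc1cc(OCOC)ccc1I | intermediate
16 | rac-1-[4-(methoxymethoxy)phenyl]prop-2-yn-1-ol (racemic carbinol) | C#CC(O)c1ccc(OCOC)cc1 | intermediate
17 | rac-3-{2-[({[diisopropyl({5-[4-(methoxymethoxy)phenyl]penta-2,4-diyn-1-yl}oxy)silyl]ethynyl}diisopropylsilyl)oxy]-4-(methoxymethoxy)phenyl}-1-[4-(methoxymethoxy)phenyl]prop-2-yn-1-ol (racemic carbinol) | CC(C)[Si](C(C)C)(OCC#CC#Cc1ccc(OCOC)cc1)C#C[Si](C(C)C)(C(C)C)Oc1cc(OCOC)ccc1C#CC(O)c1ccc(OCOC)cc1 | intermediate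
18 | 3-{2-[({[diisopropyl({5-[4-(methoxymethoxy)phenyl]penta-2,4-diyn-1-yl}oxy)silyl]ethynyl}diisopropylsilyl)oxy]-4-(methoxymethoxy)phenyl}-1-[4-(methoxymethoxy)phenyl]prop-2-yn-1-one (triyne, key-step precursor) | CC(C)[Si](C(C)C)(OCC#CC#Cc1ccc(OCOC)cc1)C#C[Si](C(C)C)(C(C)C)Oc1cc(OCOC)ccc1C#CC(=O)c1ccc(OCOC)cc1 | intermediate
19 | doubly silicon-tethered cyclotrimer: ring A fused to a 1,1-diisopropyl-1,3-dihydro-2,1-benzoxasilole (silicon on position 4 of ring A, OCH2 on position 5) and to a 6,6-diisopropyl-6H-dibenzo[c,e][1,2]oxasiline (silicon on position 3 of ring A, oxygen on the ortho carbon of ring B, OMOM para on ring B), with 4-(methoxymethoxy)benzoyl on position 1 and [4-(methoxymethoxy)phenyl]ethynyl on position 6 of ring A | O=C(c1c(C#Cc2ccc(OCOC)cc2)c2CO[Si](C(C)C)(C(C)C)c2c2c1-c1ccc(OCOC)cc1O[Si]2(C(C)C)C(C)C)c1ccc(OCOC)cc1 | intermediate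
20 | {5,6-bis[fluorodi(isopropyl)silyl]-2'-hydroxy-4-(hydroxymethyl)-4'-(methoxymethoxy)-3-{[4-(methoxymethoxy)phenyl]ethynyl}-[1,1'-biphenyl]-2-yl}[4-(methoxymethoxy)phenyl]methanone | O=C(c1c(C#Cc2ccc(OCOC)cc2)c(CO)c([Si](F)(C(C)C)C(C)C)c([Si](F)(C(C)C)C(C)C)c1-c1ccc(OCOC)cc1O)c1ccc(OCOC)cc1 | intermediate
21 | {2'-hydroxy-4-(hydroxymethyl)-4'-(methoxymethoxy)-3-{[4-(methoxymethoxy)phenyl]ethynyl}-[1,1'-biphenyl]-2-yl}[4-(methoxymethoxy)phenyl]methanone | O=C(c1c(C#Cc2ccc(OCOC)cc2)c(CO)ccc1-c1ccc(OCOC)cc1O)c1ccc(OCOC)cc1 | intermediate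
22 | 4-bromophenol | Oc1ccc(Br)cc1 | starting material
23 | 1-bromo-4-(methoxymethoxy)benzene | COCOc1ccc(Br)cc1 | intermediate
24 | 4-(methoxymethoxy)phenyllithium | [Li]c1ccc(OCOC)cc1 | intermediate
25 | {2'-hydroxy-4-(hydroxymethyl)-4'-(methoxymethoxy)-3-{[4-(methoxymethoxy)phenyl]ethynyl}-[1,1'-biphenyl]-2-yl}bis[4-(methoxymethoxy)phenyl]methanol | OC(c1ccc(OCOC)cc1)(c1ccc(OCOC)cc1)c1c(C#Cc2ccc(OCOC)cc2)c(CO)ccc1-c1ccc(OCOC)cc1O | intermediate
26 | {2',4'-dihydroxy-4-(hydroxymethyl)-3-[(4-hydroxyphenyl)ethynyl]-[1,1'-biphenyl]-2-yl}bis(4-hydroxyphenyl)methanol | OC(c1ccc(O)cc1)(c1ccc(O)cc1)c1c(C#Cc2ccc(O)cc2)c(CO)ccc1-c1ccc(O)cc1O | intermediate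
27 | selaginellin F, 4-{[2',4'-dihydroxy-4-(hydroxymethyl)-3-[(4-hydroxyphenyl)ethynyl]-[1,1'-biphenyl]-2-yl](4-hydroxyphenyl)methylidene}cyclohexa-2,5-dien-1-one (no stereocentre) | O=C1C=CC(=C(c2ccc(O)cc2)c2c(-c3ccc(O)cc3O)ccc(CO)c2C#Cc2ccc(O)cc2)C=C1 | target

**Count and risks**

Total step count: 15.
Longest linear sequence: 12 steps (1 → 2 → 3 → 4 → 6 → 10 → 15 → 17 → 18 → 19 → 21 → 25 → 27; steps 1–5, 7, 9–12, 14, 15).

Steps most likely to fail:

Step 11. The two bulky Si(iPr)2 groups may slow insertion of the third alkyne into the crowded rhodacycle, so that the catalyst is tied up or intermolecular oligomerisation takes over; in addition, PPh3 released from the catalyst may add in conjugate fashion to the electrophilic ynone. The fallback sets out from carbinol 17, one step before the oxidation, and moves the ring closure to the less electrophilic carbinol oxidation level under cobalt mediation. Stoichiometric CpCo(CO)2 in refluxing toluene under irradiation should close the same three rings through a cobaltacyclopentadiene and give the cyclised racemic diarylcarbinol F1. Dess–Martin periodinane in CH2Cl2 then oxidises the hindered benzylic alcohol to the ketone, and the route is rejoined at 19.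

Step 12. Cleavage of the aryl–Si bond at position 3 of ring A (meta to the ketone and flanked on both sides) may stall, and under the forcing basic fluoride conditions the freed benzylic alkoxide may add across the neighbouring arylethynyl triple bond. The fallback sets out from 19 and separates Si–O opening from C–Si cleavage. HF·pyridine in THF at 0 °C should open only the two Si–O bonds and give the bis(fluorosilyl) diol 20 as an isolated compound. MOMCl and iPr2NEt cap both hydroxyls to give the bis(fluorosilyl) bis-MOM ether F2. Bu4NF in wet DMF at 80 °C can then be forced without a free hydroxyl beside the alkyne and should deliver the fully MOM-protected biaryl ketone F3. Addition of aryllithium 24 (from 23 and n-BuLi) gives the hexa-MOM triarylcarbinol F4, and aqueous HCl in MeOH/THF removes all six MOM groups and dehydrates, which rejoins the route at 27.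

Step 7. A second substitution at the new silicon, exchange of the alkoxy group on the first silicon by the acetylide, or hydrolysis of the chlorosilane before the phenol is attached would all erode the unsymmetrical bis-silylethyne. The fallback sets out from 10 and replaces the moisture-sensitive chlorosilane by an isolable hydrosilane. Acetylide 13 (LiN(SiMe3)2, THF, −78 °C) is quenched with chlorodiisopropylsilane to give the alkynyl(hydro)silane F5, which can be purified by chromatography. NBS in CH2Cl2 at 0 °C converts Si–H into Si–Br, giving the alkynylbromosilane F6, which is used at once with phenol 12, Et3N and DMAP to rejoin the route at 15.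

**Further compounds**

F1 | step 11 | racemic cyclised diarylcarbinol: compound 19 with the ketone replaced by CH(OH) | OC(c1c(C#Cc2ccc(OCOC)cc2)c2CO[Si](C(C)C)(C(C)C)c2c2c1-c1ccc(OCOC)cc1O[Si]2(C(C)C)C(C)C)c1ccc(OCOC)cc1
F2 | step 12 | {5,6-bis[fluorodi(isopropyl)silyl]-2',4'-bis(methoxymethoxy)-4-[(methoxymethoxy)methyl]-3-{[4-(methoxymethoxy)phenyl]ethynyl}-[1,1'-biphenyl]-2-yl}[4-(methoxymethoxy)phenyl]methanone | O=C(c1c(C#Cc2ccc(OCOC)cc2)c(COCOC)c([Si](F)(C(C)C)C(C)C)c([Si](F)(C(C)C)C(C)C)c1-c1ccc(OCOC)cc1OCOC)c1ccc(OCOC)cc1
F3 | step 12 | {2',4'-bis(methoxymethoxy)-4-[(methoxymethoxy)methyl]-3-{[4-(methoxymethoxy)phenyl]ethynyl}-[1,1'-biphenyl]-2-yl}[4-(methoxymethoxy)phenyl]methanone | O=C(c1c(C#Cc2ccc(OCOC)cc2)c(COCOC)ccc1-c1ccc(OCOC)cc1OCOC)c1ccc(OCOC)cc1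
F4 | step 12 | {2',4'-bis(methoxymethoxy)-4-[(methoxymethoxy)methyl]-3-{[4-(methoxymethoxy)phenyl]ethynyl}-[1,1'-biphenyl]-2-yl}bis[4-(methoxymethoxy)phenyl]methanol | OC(c1ccc(OCOC)cc1)(c1ccc(OCOC)cc1)c1c(C#Cc2ccc(OCOC)cc2)c(COCOC)ccc1-c1ccc(OCOC)cc1OCOC
F5 | step 7 | {[diisopropyl({5-[4-(methoxymethoxy)phenyl]penta-2,4-diyn-1-yl}oxy)silyl]ethynyl}diisopropylsilane | CC(C)[SiH](C(C)C)C#C[Si](C(C)C)(C(C)C)OCC#CC#Cc1ccc(OCOC)cc1
F6 | step 7 | bromo{[diisopropyl({5-[4-(methoxymethoxy)phenyl]penta-2,4-diyn-1-yl}oxy)silyl]ethynyl}diisopropylsilane | CC(C)[Si](Br)(C(C)C)C#C[Si](C(C)C)(C(C)C)OCC#CC#Cc1ccc(OCOC)cc1
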